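**Plan**
Retrosynthesis: the C8 tiglate, the C13 ether and the 1,10-epoxide are removed first. The ten-membered ring is then cut at C1–C2, the 4,5-epoxide at C5–O (back to a C5 mesylate and a C4 carbinol), the chain at C5–C6 (vinylogous aldol) and at C8–C9 (propargylation), and the butenolide is traced to a 3,4-disubstituted furan.
Forward: furan-3,4-dimethanol → C8 aldehyde → homopropargyl alcohol → E C1 vinyl iodide → butenolide → aldol with a C2–C5 aldehyde from isoprene monoxide → 4,5-epoxide → ten-membered ring (C1–C2) → tiglate, 1,10-epoxide, free C13–OH.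
Enabling feature: C1 of the E-trisubstituted C1=C10 alkene (the future 1,10-epoxide) is bonded to the C2 methylene of the ten-membered ring. This sp2–sp3 bond can be made with retention from the C1 vinyl iodide and the primary borane grown from the C4 vinyl group, while the butenolide, the trans-4,5-epoxide and the E alkene hold seven of the ten ring atoms.
Stereochemistry: C8 from a chiral phosphoric acid-catalysed propargylation; C4 from a palladium-catalysed asymmetric etherification of isoprene monoxide; C5 and C6 from a copper–pybox-catalysed anti vinylogous Mukaiyama aldol, C5 then being inverted on epoxide closure; C1 and C10 from peripheral epoxidation of the macrocyclic alkene; alkene geometries from carboalumination and from tiglic acid.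

Key step: step 15

Remark on numbering: germacrane numbering is used throughout (C1–C10 ring carbons, C11/C12/C13 butenolide α-carbon, carbonyl and hydroxymethyl carbon, C14 methyl on C10, C15 methyl on C4).
Remark on protecting groups: C8–OH is carried as its TBS ether and C13–OH as its PMB ether. C4–OH is carried as a 3,4-dimethoxybenzyl (DMB) ether, which can chelate copper in step 11 and is cleaved by DDQ ahead of PMB in step 13.
Assumption: the antipodes of the three chiral catalysts (steps 1, 6 and 11) are assigned by analogy with simpler substrates; the sense of induction would be confirmed on 3, 10 and 18 before material is carried on.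

**Route**

Step 1
Reactants: 1 isoprene monoxide (racemic 2-methyl-2-vinyloxirane) + 2 3,4-dimethoxybenzyl alcohol
Product: 3 (R)-2-[(3,4-dimethoxybenzyl)oxy]-2-methylbut-3-en-1-ol
Conditions: Pd2(dba)3·CHCl3 (1 mol%), (S,S)-DACH-phenyl ligand N,N'-[(1S,2S)-cyclohexane-1,2-diyl]bis[2-(diphenylphosphino)benzamide] (3 mol%), Et3B (1 mol%), CH2Cl2, rt
Reagents that add atoms: none
Why: Tsuji–Trost-type dynamic kinetic asymmetric allylic etherification, in which zerovalent palladium opens the racemic vinyl epoxide to an equilibrating π-allyl alkoxide, the borate formed with Et3B delivers the benzylic alcohol to the tertiary terminus, and the chiral ligand pocket should set the quaternary C4 centre as R.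

Step 2
Reactants: 3 (R)-2-[(3,4-dimethoxybenzyl)oxy]-2-methylbut-3-en-1-ol
Product: 4 (R)-2-[(3,4-dimethoxybenzyl)oxy]-2-methylbut-3-enal
Conditions: Dess–Martin periodinane, CH2Cl2, 0 °C → rt
Reagents that add atoms: none
Why: Dess–Martin oxidation of the only hydroxyl under near-neutral conditions, the quaternary α-carbon excluding both epimerisation and migration of the alkene into conjugation.

Step 3
Reactants: 5 diethyl furan-3,4-dicarboxylate
Product: 6 furan-3,4-diyldimethanol
Conditions: LiAlH4, THF, 0 °C → rt
Reagents that add atoms: none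
Why: Hydride reduction (LiAlH4) of both ester groups to the symmetric diol, the furan ring being inert.

Step 4
Reactants: 6 furan-3,4-diyldimethanol
Product: 7 {4-[(4-methoxybenzyloxy)methyl]furan-3-yl}methanol
Conditions: NaH (1.0 equiv), PMBCl (1.0 equiv), Bu4NI (cat.), THF/DMF, 0 °C → rt
Reagents that add atoms: 4-methoxybenzyl chloride, COc1ccc(CCl)cc1
Why: Williamson etherification of the monoalkoxide of a symmetric diol, statistical in outcome so that the bis-ether is separated and recovered diol is recycled.

Step 5
Reactants: 7 {4-[(4-methoxybenzyloxy)methyl]furan-3-yl}methanol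
Product: 8 4-[(4-methoxybenzyloxy)methyl]furan-3-carbaldehyde
Conditions: MnO2, CH2Cl2, rt
Reagents that add atoms: none
Why: MnO2 oxidation of a heteroaryl carbinol (benzylic-type activation) stops at the aldehyde and leaves the PMB ether alone.

Step 6
Reactants: 8 4-[(4-methoxybenzyloxy)methyl]furan-3-carbaldehyde + 9 allenylboronic acid pinacol ester
Product: 10 (S)-1-{4-[(4-methoxybenzyloxy)methyl]furan-3-yl}but-3-yn-1-ol
Conditions: (S)-TRIP phosphoric acid (5 mol%), 4 Å MS, toluene, −20 °C; aqueous work-up
Reagents that add atoms: none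
Why: Brønsted acid-catalysed asymmetric propargylation, an SE2' allenylboration through a six-membered chair transition state in which the chiral phosphate binds the boronate oxygen and the formyl hydrogen, so that catalyst control should set C8 as S.

Step 7
Reactants: 10 (S)-1-{4-[(4-methoxybenzyloxy)methyl]furan-3-yl}but-3-yn-1-ol
Product: 11 tert-butyldimethylsilyl ether of 10 (C8–OTBS)
Conditions: TBSCl, imidazole, DMF, rt
Reagents that add atoms: tert-butyldimethylsilyl chloride, CC(C)(C)[Si](C)(C)Cl
Why: Standard silylation of the secondary alcohol, which masks C8–OH through the Lewis-acidic and basic steps that follow.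

Step 8
Reactants: 11 tert-butyldimethylsilyl ether of 10
Product: 13 3-[(1S,3E)-1-(tert-butyldimethylsilyloxy)-4-iodo-3-methylbut-3-en-1-yl]-4-[(4-methoxybenzyloxy)methyl]furan, via alkenylalane 12 (not isolated)
Conditions: Me3Al (2.5 equiv), Cp2ZrCl2 (25 mol%), CH2Cl2, 0 °C → rt; then I2, THF, −30 °C
Reagents that add atoms: trimethylaluminium, C[Al](C)C; iodine, II
Why: Negishi zirconium-catalysed carboalumination adds methyl and aluminium syn across the terminal alkyne with methyl on the internal carbon (C10), and iododealumination with retention gives the E C1 vinyl iodide.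

Step 9
Reactants: 13 vinyl iodide furan
Product: 15 4-[(1S,3E)-1-(tert-butyldimethylsilyloxy)-4-iodo-3-methylbut-3-en-1-yl]-3-[(4-methoxybenzyloxy)methyl]furan-2(5H)-one, via hydroxybutenolide 14 (not isolated)
Conditions: O2, hν (visible), tetraphenylporphyrin (cat.), iPr2NEt, CH2Cl2, −78 °C; then NaBH4, MeOH, −20 → 0 °C; dilute HCl work-up
Reagents that add atoms: dioxygen, O=O
Why: Singlet oxygen adds across the furan ([4+2]), the hindered amine removes the less hindered bridgehead hydrogen at C12 (Kornblum–DeLaMare fragmentation) so that C12 becomes the lactone carbonyl and C6 the hemiacetal, and borohydride reduction of the ring-opened C6 aldehyde followed by relactonisation gives the butenolide.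

Step 10
Reactants: 15 butenolide
Product: 16 2-(trimethylsilyloxy)furan of 15 (C12–OSiMe3, C6–H aromatic)
Conditions: TMSOTf, Et3N, CH2Cl2, 0 °C; pentane extraction, used crude
Reagents that add atoms: trimethylsilyl trifluoromethanesulfonate, C[Si](C)(C)OS(=O)(=O)C(F)(F)F
Why: Soft enolisation with silyl triflate and amine removes a γ-hydrogen at C6 because the resulting 2-silyloxyfuran is aromatic.

Step 11
Reactants: 16 2-(trimethylsilyloxy)furan + 4 (R)-2-[(3,4-dimethoxybenzyl)oxy]-2-methylbut-3-enal
Product: 18 (5S)-5-{(1S,2R)-2-[(3,4-dimethoxybenzyl)oxy]-1-hydroxy-2-methylbut-3-en-1-yl}-4-[(1S,3E)-1-(tert-butyldimethylsilyloxy)-4-iodo-3-methylbut-3-en-1-yl]-3-[(4-methoxybenzyloxy)methyl]furan-2(5H)-one (4R,5S,6S,8S), via silyl ether 17 (not isolated)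
Conditions: [Cu((S,S)-Ph-pybox)](SbF6)2 (10 mol%), CH2Cl2, −78 °C; then 1 M HCl, THF, 0 °C
Reagents that add atoms: none
Why: Vinylogous Mukaiyama aldol addition in which the aldehyde chelates divalent copper through its carbonyl and benzylic ether oxygens, the C2-symmetric pybox ligand leaves open the aldehyde face that gives 5S (catalyst control, helped by the similar size of methyl and vinyl on C4), the silyloxyfuran reacts at C6 because C11 is fully substituted, and the open transition state of furan dienolates with chelated alkoxy aldehydes should be anti-selective, which sets 6S.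

Step 12
Reactants: 18 anti aldol adduct
Product: 19 C5 methanesulfonate of 18
Conditions: MsCl, Et3N, CH2Cl2, −40 °C
Reagents that add atoms: methanesulfonyl chloride, CS(=O)(=O)Cl
Why: Sulfonylation of the only free hydroxyl through the sulfene pathway, run cold so that the amine does not trigger elimination toward C6.

Step 13
Reactants: 19 C5 methanesulfonate
Product: 20 C4 tertiary alcohol C5 methanesulfonate (DMB ether removed)
Conditions: DDQ (1.1 equiv), CH2Cl2/pH 7 buffer, 0 °C
Reagents that add atoms: none
Why: Oxidative cleavage of a benzylic ether by DDQ (charge-transfer complex, hydride abstraction, hydrolysis), the 3,4-dimethoxybenzyl ether reacting well ahead of the less electron-rich PMB ether at C13.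

Step 14
Reactants: 20 hydroxy methanesulfonate
Product: 21 (5S)-5-[(2R,3R)-3-methyl-3-vinyloxiran-2-yl]-4-[(1S,3E)-1-(tert-butyldimethylsilyloxy)-4-iodo-3-methylbut-3-en-1-yl]-3-[(4-methoxybenzyloxy)methyl]furan-2(5H)-one (4R,5R,6S,8S)
Conditions: K2CO3, MeOH, 0 °C
Reagents that add atoms: none
Why: Intramolecular Williamson reaction (3-exo-tet SN2) in which the C4 alkoxide displaces the C5 mesylate with inversion, turning the 4R,5S hydroxy mesylate into the 4R,5R trans-epoxide.

Step 15
Reactants: 21 vinyl iodide vinyl epoxide butenolide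
Product: 23 8-O-TBS 13-O-PMB (4R,5R,6S,8S)-4,5-epoxygermacra-1(10)E,7(11)-dien-6,12-olide, via alkylborane 22 (not isolated)
Conditions: 9-BBN (1.5 equiv), THF, 0 °C → rt; then slow addition to Pd(dppf)Cl2 (20 mol%), AsPh3 (20 mol%), Cs2CO3 (3 equiv), DMF/THF/H2O, rt, 1 mM
Reagents that add atoms: none
Why: 9-BBN adds anti-Markovnikov to the monosubstituted C2=C3 vinyl group only (the butenolide alkene is tetrasubstituted and electron-poor, the vinyl iodide trisubstituted) to give the primary C2 borane 22; zerovalent palladium then inserts into the C1–I bond with retention, the base-activated borate transfers the C2 alkyl group to palladium, and reductive elimination forms C1–C2. The closest known reaction type is the intramolecular B-alkyl Suzuki–Miyaura macrocyclisation of ω-alkenyl vinyl iodides, for which ten-membered carbocycles lie at the small end of the range. The ten-membered ring closes end-to-end at an sp2–sp3 bond by reductive elimination from an eleven-membered alkyl(alkenyl)palladacycle, with the E C1=C10 alkene ending up endocyclic. No stereocentre is created; C4, C5, C6 and C8 are carried through, and the E geometry fixed by carboalumination cannot scramble. The step needs cyclisation to beat oligomerisation and the base to spare the C6–H/epoxide array: high dilution with slow addition, AsPh3 and Cs2CO3 at room temperature are meant to secure both, and the butenolide, the trans-epoxide and the E alkene hold seven of the ten ring atoms in a turn that brings C1 and C2 together.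

Step 16
Reactants: 23 macrocyclic TBS ether
Product: 24 13-O-PMB (4R,5R,6S,8S)-4,5-epoxy-8-hydroxygermacra-1(10)E,7(11)-dien-6,12-olide
Conditions: TBAF, AcOH (1:1), THF, 0 °C → rt
Reagents that add atoms: none
Why: Fluoride-mediated desilylation buffered with acetic acid so that neither the butenolide C6–H nor the epoxide is exposed to free alkoxide or to strong acid.

Step 17
Reactants: 24 C8 alcohol + 25 tiglic acid
Product: 26 8-O-tigloyl 13-O-PMB (4R,5R,6S,8S)-4,5-epoxygermacra-1(10)E,7(11)-dien-6,12-olide
Conditions: DCC, DMAP (cat.), CH2Cl2, 0 °C → rt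
Reagents that add atoms: none
Why: Steglich esterification (carbodiimide activation with acyl transfer through DMAP) of the secondary C8 alcohol, the E geometry of tiglic acid being the stable one and preserved.

Step 18
Reactants: 26 tiglate
Product: 27 8-O-tigloyl 13-O-PMB (1R,4R,5R,6S,8S,10R)-1,10:4,5-diepoxygermacr-7(11)-en-6,12-olide
Conditions: DMDO (acetone solution), CH2Cl2, −20 → 0 °C
Reagents that add atoms: dimethyldioxirane, CC1(C)OO1
Why: Prilezhaev-type epoxidation by a neutral dioxirane of the only electron-rich alkene, attack from the outer (peripheral) face of the E C1=C10 bond of the ten-membered ring setting C1 and C10 together as 1R,10R, while the tiglate and butenolide alkenes are too electron-poor to react.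

Step 19
Reactants: 27 diepoxide PMB ether
Product: 28 target CNP0111480.1
Conditions: DDQ, CH2Cl2/pH 7 buffer, 0 °C → rt
Reagents that add atoms: none
Why: Oxidative removal of the PMB ether by DDQ under buffered neutral conditions that spare the two epoxides, the tiglate and the butenolide.

**Compound list**

1 | isoprene monoxide (racemic 2-methyl-2-vinyloxirane) | CC1(C=C)CO1 | starting material
2 | 3,4-dimethoxybenzyl alcohol | COc1ccc(CO)cc1OC | starting material
3 | (R)-2-[(3,4-dimethoxybenzyl)oxy]-2-methylbut-3-en-1-ol | OC[C@](C)(OCc1ccc(OC)c(OC)c1)C=C | intermediate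
4 | (R)-2-[(3,4-dimethoxybenzyl)oxy]-2-methylbut-3-enal | O=C[C@](C)(OCc1ccc(OC)c(OC)c1)C=C | intermediate
5 | diethyl furan-3,4-dicarboxylate | CCOC(=O)c1cocc1C(=O)OCC | starting material
6 | furan-3,4-diyldimethanol | OCc1cocc1CO | intermediate
7 | {4-[(4-methoxybenzyloxy)methyl]furan-3-yl}methanol | OCc1cocc1COCc1ccc(OC)cc1 | intermediate
8 | 4-[(4-methoxybenzyloxy)methyl]furan-3-carbaldehyde | O=Cc1cocc1COCc1ccc(OC)cc1 | intermediate
9 | allenylboronic acid pinacol ester | C=C=CB1OC(C)(C)C(C)(C)O1 | starting material
10 | (S)-1-{4-[(4-methoxybenzyloxy)methyl]furan-3-yl}but-3-yn-1-ol | C#CC[C@H](O)c1cocc1COCc1ccc(OC)cc1 | intermediate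
11 | TBS ether of 10 | C#CC[C@H](O[Si](C)(C)C(C)(C)C)c1cocc1COCc1ccc(OC)cc1 | intermediate
12 | (E)-alkenyl(dimethyl)alane from 11, formed in the flask | C[Al](C)/C=C(\C)C[C@H](O[Si](C)(C)C(C)(C)C)c1cocc1COCc1ccc(OC)cc1 | intermediate
13 | 3-[(1S,3E)-1-(TBSO)-4-iodo-3-methylbut-3-en-1-yl]-4-[(PMBO)methyl]furan | I/C=C(\C)C[C@H](O[Si](C)(C)C(C)(C)C)c1cocc1COCc1ccc(OC)cc1 | intermediate
14 | 5-hydroxybutenolide (C6 hemiacetal, both epimers), formed in the flask | I/C=C(\C)C[C@H](O[Si](C)(C)C(C)(C)C)C1=C(COCc2ccc(OC)cc2)C(=O)OC1O | intermediate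
15 | 4-[(1S,3E)-1-(TBSO)-4-iodo-3-methylbut-3-en-1-yl]-3-[(PMBO)methyl]furan-2(5H)-one | I/C=C(\C)C[C@H](O[Si](C)(C)C(C)(C)C)C1=C(COCc2ccc(OC)cc2)C(=O)OC1 | intermediate
16 | 2-(trimethylsilyloxy)furan of 15 | I/C=C(\C)C[C@H](O[Si](C)(C)C(C)(C)C)c1coc(O[Si](C)(C)C)c1COCc1ccc(OC)cc1 | intermediate
17 | C5 O-trimethylsilyl ether of aldol adduct 18, formed in the flask | I/C=C(\C)C[C@H](O[Si](C)(C)C(C)(C)C)C1=C(COCc2ccc(OC)cc2)C(=O)O[C@@H]1[C@H](O[Si](C)(C)C)[C@](C)(OCc1ccc(OC)c(OC)c1)C=C | intermediate
18 | anti aldol adduct (4R,5S,6S,8S): C5–OH, C4–ODMB | I/C=C(\C)C[C@H](O[Si](C)(C)C(C)(C)C)C1=C(COCc2ccc(OC)cc2)C(=O)O[C@@H]1[C@H](O)[C@](C)(OCc1ccc(OC)c(OC)c1)C=C | intermediate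
19 | C5 methanesulfonate of 18 | I/C=C(\C)C[C@H](O[Si](C)(C)C(C)(C)C)C1=C(COCc2ccc(OC)cc2)C(=O)O[C@@H]1[C@H](OS(C)(=O)=O)[C@](C)(OCc1ccc(OC)c(OC)c1)C=C | intermediate
20 | C4 alcohol C5 methanesulfonate | I/C=C(\C)C[C@H](O[Si](C)(C)C(C)(C)C)C1=C(COCc2ccc(OC)cc2)C(=O)O[C@@H]1[C@H](OS(C)(=O)=O)[C@](C)(O)C=C | intermediate
21 | cyclisation precursor (4R,5R,6S,8S): C1 vinyl iodide, C8–OTBS, C13–OPMB, C4 vinyl 4,5-epoxide | I/C=C(\C)C[C@H](O[Si](C)(C)C(C)(C)C)C1=C(COCc2ccc(OC)cc2)C(=O)O[C@@H]1[C@H]1O[C@]1(C)C=C | intermediate
22 | C2 B-alkyl-9-borabicyclo[3.3.1]nonane from 21, formed in the flask | I/C=C(\C)C[C@H](O[Si](C)(C)C(C)(C)C)C1=C(COCc2ccc(OC)cc2)C(=O)O[C@@H]1[C@H]1O[C@]1(C)CCB1C2CCCC1CCC2 | intermediate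
23 | 8-O-TBS 13-O-PMB (4R,5R,6S,8S)-4,5-epoxygermacra-1(10)E,7(11)-dien-6,12-olide | CC(C)(C)[Si](C)(C)O[C@H]1C/C(C)=C/CC[C@@]2(C)O[C@@H]2[C@H]2OC(=O)C(COCc3ccc(OC)cc3)=C12 | intermediate
24 | 13-O-PMB 4,5-epoxy-8-hydroxygermacra-1(10)E,7(11)-dien-6,12-olide | O[C@H]1C/C(C)=C/CC[C@@]2(C)O[C@@H]2[C@H]2OC(=O)C(COCc3ccc(OC)cc3)=C12 | intermediate
25 | tiglic acid | C/C=C(\C)C(=O)O | starting material
26 | 8-O-tigloyl 13-O-PMB 4,5-epoxygermacra-1(10)E,7(11)-dien-6,12-olide | C/C=C(\C)C(=O)O[C@H]1C/C(C)=C/CC[C@@]2(C)O[C@@H]2[C@H]2OC(=O)C(COCc3ccc(OC)cc3)=C12 | intermediate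
27 | 8-O-tigloyl 13-O-PMB (1R,4R,5R,6S,8S,10R)-1,10:4,5-diepoxygermacr-7(11)-en-6,12-olide | C/C=C(\C)C(=O)O[C@H]1C[C@@]2(C)O[C@@H]2CC[C@@]2(C)O[C@@H]2[C@H]2OC(=O)C(COCc3ccc(OC)cc3)=C12 | intermediate
28 | CNP0111480.1 | C/C=C(\C)C(=O)O[C@H]1C[C@@]2(C)O[C@@H]2CC[C@@]2(C)O[C@@H]2[C@H]2OC(=O)C(CO)=C12 | target

**Totals**
Total step count: 19.
Longest linear sequence: 17 steps (5 → 28, steps 3–19); the aldehyde 4 is made in 2 steps and joined in step 11.

**Steps most likely to fail**

1. Step 15 (ring closure). Intermolecular coupling may outrun closure of the strained ten-membered ring. The alkylpalladium may be lost to protodeboronation or β-hydride elimination. The aqueous base may deprotonate C6 and open the neighbouring epoxide. Fallback (same bond, different organometallic and a non-basic coupling): from 21, hydroboration with 9-BBN as in step 15 followed by oxidation with NaBO3·4H2O would give the C2 primary alcohol F3. MsCl/Et3N would give the primary mesylate F4 and NaI in acetone the primary iodide F5. Activated zinc dust in THF/DMA should insert into the alkyl C–I bond much faster than into the alkenyl C–I bond and give the alkylzinc iodide F6. An intramolecular Negishi coupling (Pd2(dba)3, tri(2-furyl)phosphine, THF, high dilution) would then close C1–C2 and return to 23.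

2. Step 11 (vinylogous aldol). The hindered 3,4-disubstituted silyloxyfuran may turn over slowly on the copper catalyst. Facial selectivity at C5 may erode, because methyl and vinyl on C4 differ little in size. The anti relation between C5 and C6 may not be reached, or the C8 centre may be mismatched with the catalyst. Fallback (substrate control followed by thermodynamic correction instead of catalyst control): from 16 and 4, BF3·OEt2 in CH2Cl2 at −78 °C should follow the usual syn preference of Lewis-acid vinylogous aldols of silyloxyfurans and Felkin–Anh addition (ether oxygen anti, nucleophile past the methyl group). This would give the 5,6-syn aldol adduct F1, the C6 epimer of 18. Et3N with catalytic DMAP in CH2Cl2 would then epimerise C6 through the 2-hydroxyfuran tautomer; the epimers would be separated, the syn isomer resubmitted, and the route rejoined at 18.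

3. Step 14 (epoxide closure; the mesylate is exposed from step 12 on). Deprotonation at C6, γ to the lactone carbonyl, may expel the C5 mesylate (E1cB) and give a γ-alkylidene butenolide in competition with closure. Fallback (neutral activation, no sulfonate and no carbonate base): from 18, DDQ in wet CH2Cl2 would remove the DMB ether and give the C4,C5-diol F2. A Mitsunobu cyclodehydration (PPh3, DIAD, THF, 0 °C → rt) would activate the secondary C5 hydroxyl as its oxyphosphonium ion, which the tertiary C4 hydroxyl displaces with inversion, returning to 21.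

**Further compounds**
F1 | step 11 | 5,6-syn aldol adduct (4R,5S,6R,8S), C6 epimer of 18 | I/C=C(\C)C[C@H](O[Si](C)(C)C(C)(C)C)C1=C(COCc2ccc(OC)cc2)C(=O)O[C@H]1[C@H](O)[C@](C)(OCc1ccc(OC)c(OC)c1)C=C
F2 | step 14 | C4,C5-diol (4R,5S,6S,8S) | I/C=C(\C)C[C@H](O[Si](C)(C)C(C)(C)C)C1=C(COCc2ccc(OC)cc2)C(=O)O[C@@H]1[C@H](O)[C@](C)(O)C=C
F3 | step 15 | C2 primary alcohol from 21 | I/C=C(\C)C[C@H](O[Si](C)(C)C(C)(C)C)C1=C(COCc2ccc(OC)cc2)C(=O)O[C@@H]1[C@H]1O[C@]1(C)CCO
F4 | step 15 | C2 primary methanesulfonate | I/C=C(\C)C[C@H](O[Si](C)(C)C(C)(C)C)C1=C(COCc2ccc(OC)cc2)C(=O)O[C@@H]1[C@H]1O[C@]1(C)CCOS(C)(=O)=O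
F5 | step 15 | C2 primary iodide | I/C=C(\C)C[C@H](O[Si](C)(C)C(C)(C)C)C1=C(COCc2ccc(OC)cc2)C(=O)O[C@@H]1[C@H]1O[C@]1(C)CCI
F6 | step 15 | C2 alkylzinc iodide | I/C=C(\C)C[C@H](O[Si](C)(C)C(C)(C)C)C1=C(COCc2ccc(OC)cc2)C(=O)O[C@@H]1[C@H]1O[C@]1(C)CC[Zn]I
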